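**Retrosynthetic overview**
- Endgame: the target comes from a 16‑O‑silyl tetraol by peracetylation and desilylation; C4 is set by MnO2 oxidation and CBS reduction of the macrocyclic enone.
- Ten‑membered ring (formed last): intramolecular CrCl2/NiCl2 coupling of the C5 vinyl iodide onto the C4 aldehyde. The epoxide is installed just before by 9‑OH‑directed VO(acac)2 epoxidation.
- γ‑Lactone (second ring): chelation‑controlled ester‑enolate aldol addition to the C8 ketone, lactonisation onto O7, equilibration at C17.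
- Key union: intermolecular boron aldol forming C7–C8 between the ring A alkoxymethyl ketone (fragment 1) and 4‑silyloxybut‑2‑ynal (fragment 2). C7 is then set by transfer hydrogenation, C9 by 1,3‑syn reduction, and the Z‑iodoalkene by hydroalumination–iodination.
- Ring A (first ring): asymmetric Birch reduction–methylation of a 2‑methoxy‑5‑methylbenzamide (C1), Brown allylation (C2), CBS reduction then Still–Wittig [2,3] shift (C9 onto C10).

Assumption: the Birch reduction–methylation of the (S)‑prolinol‑derived benzamide 4 gives the C1 configuration drawn for 6; if the sense were opposite, the (R)‑auxiliary would be used with no other change.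

Labels: C1–C20 are the briarane positions of the target (C15 = methyl on C1, C16 = CH2O on C5, C17/C18/C19 = lactone CH(CH3)C=O, C20 = methyl on C11). β is the face of ring A that carries Me‑15. TBS = tert‑butyldimethylsilyl, TBDPS = tert‑butyldiphenylsilyl, PMB = 4‑methoxybenzyl, MOM = methoxymethyl, DMP = Dess–Martin periodinane.

**Route**

Step 1
Reactants: 1 2-methoxy-5-methylbenzoic acid; 2 (S)-2-(methoxymethyl)pyrrolidine
Product: 4 chiral benzamide, via acyl chloride 3 (not isolated)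
Conditions: (COCl)2, cat. DMF, CH2Cl2, 0 °C to rt; then 2, Et3N, CH2Cl2, 0 °C
Reagents that add atoms: none
Why: Schotten–Baumann-type acylation of the secondary amine by the in situ acid chloride attaches the chiral auxiliary without creating a stereocentre.

Step 2
Reactants: 4 chiral benzamide
Product: 6 Birch diene amide, via potassium amide enolate 5 (not isolated)
Conditions: K (2.2 equiv), NH3(l)/THF, t-BuOH (1 equiv), −78 °C; then MeI, −78 °C
Reagents that add atoms: iodomethane, CI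
Why: Schultz asymmetric Birch reduction–alkylation, in which the chelated potassium amide enolate is methylated on the face away from the auxiliary's methoxymethyl arm, sets quaternary C1 (Me-15 β, carboxamide carbon C2 α) while the OMe- and Me-bearing arene carbons become the C14 enol ether and the C10=C11 alkene.

Step 3
Reactants: 6 Birch diene amide
Product: 7 keto amide
Conditions: 1 M HCl, THF, 0 °C to rt
Reagents that add atoms: water, O
Why: Acid-catalysed enol ether hydrolysis unmasks the C14 ketone, and because C1 is quaternary the C10=C11 alkene cannot move into conjugation.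

Step 4
Reactants: 7 keto amide
Product: 8 hydroxy amide
Conditions: NaBH4, MeOH, −20 °C
Reagents that add atoms: none
Why: Borohydride reduction under steric approach control delivers hydride anti to the bulky carboxamide on C1, so the new 14-OH is α (cis to C2, trans to Me-15).

Step 5
Reactants: 8 hydroxy amide
Product: 9 silyl ether amide
Conditions: TBSOTf, 2,6-lutidine, CH2Cl2, 0 °C
Reagents that add atoms: tert-butyldimethylsilyl triflate, CC(C)(C)[Si](C)(C)OS(=O)(=O)C(F)(F)F
Why: Silyl triflate silylation protects the hindered secondary 14-OH as a base- and hydride-stable ether.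

Step 6
Reactants: 9 silyl ether amide
Product: 10 neopentyl alcohol
Conditions: LiNH2BH3 (from LiN(i-Pr)2 and BH3·NH3), THF, 0 °C to rt
Reagents that add atoms: none
Why: Myers lithium amidotrihydroborate reduction cleaves the C–N bond of the hindered tertiary amide to give the primary alcohol (C2) and returns the auxiliary, leaving C1 untouched.

Step 7
Reactants: 10 neopentyl alcohol
Product: 11 neopentyl aldehyde
Conditions: DMP, NaHCO3, CH2Cl2, rt
Reagents that add atoms: none
Why: Dess–Martin oxidation gives the non-enolisable C2 aldehyde without risk to the quaternary centre.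

Step 8
Reactants: 11 neopentyl aldehyde
Product: 12 homoallylic alcohol
Conditions: (+)-Ipc2BOMe [from (−)-α-pinene], allylMgBr, Et2O, 0 °C to rt; then 11, −78 °C; NaOH, H2O2
Reagents that add atoms: allylmagnesium bromide, C=CC[Mg]Br
Why: Brown asymmetric allylboration through a chair Zimmerman–Traxler transition state is reagent-controlled and gives the (2R)-carbinol with the three carbons that become C3, C4 and a sacrificial terminal CH2.

Step 9
Reactants: 12 homoallylic alcohol
Product: 13 bis-silyl ether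
Conditions: TBSOTf, 2,6-lutidine, CH2Cl2, 0 °C
Reagents that add atoms: tert-butyldimethylsilyl triflate, CC(C)(C)[Si](C)(C)OS(=O)(=O)C(F)(F)F
Why: Silyl triflate silylation protects the neopentyl 2-OH for the long sequence that follows.

Step 10
Reactants: 13 bis-silyl ether
Product: 14 ring A enone
Conditions: Rh2(cap)4 (dirhodium tetracaprolactamate, 1 mol %), t-BuOOH (5 equiv), K2CO3, CH2Cl2, rt
Reagents that add atoms: tert-butyl hydroperoxide, CC(C)(C)OO
Why: Catalytic allylic oxidation of the ring alkene occurs at C12, the only ring allylic methylene (C1 is quaternary), giving the C12 enone while the less reactive terminal alkene survives.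

Step 11
Reactants: 14 ring A enone
Product: 15 allylic alcohol
Conditions: (R)-2-methyl-CBS-oxazaborolidine (0.2 equiv), BH3·SMe2, THF, −30 °C; MeOH
Reagents that add atoms: none
Why: Corey–Bakshi–Shibata reduction with the α-methylated alkene as the large group is reagent-controlled and gives the 12β-alcohol (12S).

Step 12
Reactants: 15 allylic alcohol
Product: 16 stannylmethyl ether
Conditions: KH, 18-crown-6, Bu3SnCH2I, THF, 0 °C to rt
Reagents that add atoms: (iodomethyl)tributylstannane, CCCC[Sn](CCCC)(CCCC)CI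
Why: Williamson etherification of the potassium alkoxide installs the Still stannylmethyl group on O12 without touching the stereocentre.

Step 13
Reactants: 16 stannylmethyl ether
Product: 18 C9 primary alcohol, via alkoxymethyllithium 17 (not isolated)
Conditions: n-BuLi, THF, −78 to −40 °C
Reagents that add atoms: none
Why: Still–Wittig [2,3]-sigmatropic rearrangement after tin–lithium exchange is suprafacial, so the CH2OH carbon (C9) is delivered to C10 on the β face vacated by O12 and the alkene moves to C11=C12.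

Step 14
Reactants: 18 C9 primary alcohol
Product: 19 C9 aldehyde
Conditions: DMP, NaHCO3, CH2Cl2, 0 °C
Reagents that add atoms: none
Why: Buffered Dess–Martin oxidation gives the aldehyde under neutral conditions that avoid epimerisation at C10 or migration of the C11=C12 alkene.

Step 15
Reactants: 19 C9 aldehyde
Product: 20 C9 carbinol
Conditions: Bu3SnCH2OPMB, n-BuLi, THF, −78 °C; then 19, −78 °C
Reagents that add atoms: tributyl{[(4-methoxybenzyl)oxy]methyl}stannane, CCCC[Sn](CCCC)(CCCC)COCc1ccc(OC)cc1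
Why: Addition of the small α-alkoxymethyllithium (tin–lithium exchange) to the hindered aldehyde adds C8 with its protected oxygen, and the C9 configuration is irrelevant because it is oxidised next.

Step 16
Reactants: 20 C9 carbinol
Product: 21 ring A alkoxymethyl ketone (fragment 1)
Conditions: DMP, NaHCO3, CH2Cl2, rt
Reagents that add atoms: none
Why: Dess–Martin oxidation gives the α-alkoxy ketone needed as the aldol donor.

Step 17
Reactants: 22 but-2-yne-1,4-diol
Product: 23 monosilyl butynediol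
Conditions: 22 (3 equiv), TBDPSCl (1 equiv), imidazole, DMF, 0 °C
Reagents that add atoms: tert-butyldiphenylsilyl chloride, CC(C)(C)[Si](Cl)(c1ccccc1)c1ccccc1
Why: Statistical monosilylation with excess of the cheap symmetric diol gives the mono-protected alcohol.

Step 18
Reactants: 23 monosilyl butynediol
Product: 24 silyloxybutynal (fragment 2)
Conditions: MnO2, CH2Cl2, rt
Reagents that add atoms: none
Why: MnO2 oxidises the propargylic alcohol selectively to the ynal.

Step 19
Reactants: 21 ring A alkoxymethyl ketone (fragment 1); 24 silyloxybutynal (fragment 2)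
Product: 26 aldol adduct, via boron enolate 25 (not isolated)
Conditions: Bu2BOTf, i-Pr2NEt, CH2Cl2, −78 to 0 °C; then 24, −78 °C; pH 7 buffer, MeOH, H2O2
Reagents that add atoms: none
Why: Boron-mediated intermolecular aldol addition, in which soft enolisation occurs only at the alkoxymethyl carbon C8 (the C10 methine is too hindered) and the Z-enolate adds 1,2 to the ynal, forms the C7–C8 bond; the new stereocentres need no control because C7 is reset in steps 20–21 and C8 is later oxidised.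

Step 20
Reactants: 26 aldol adduct
Product: 27 ynedione
Conditions: DMP, NaHCO3, CH2Cl2, 0 °C
Reagents that add atoms: none
Why: Dess–Martin oxidation of the propargylic alcohol erases the uncontrolled C7 centre and gives an ynone that can be reduced under catalyst control.

Step 21
Reactants: 27 ynedione
Product: 28 propargylic alcohol
Conditions: RuCl[(R,R)-TsDPEN](p-cymene) (5 mol %), HCO2H/Et3N (5:2), CH2Cl2, rt
Reagents that add atoms: none
Why: Noyori asymmetric transfer hydrogenation reduces only the alkynyl ketone (the hindered dialkyl C9 ketone is inert) and the (R,R)-catalyst gives the (7S)-alcohol.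

Step 22
Reactants: 28 propargylic alcohol
Product: 29 syn-diol
Conditions: Et2BOMe, THF/MeOH (4:1), −78 °C; NaBH4
Reagents that add atoms: none
Why: Narasaka–Prasad reduction through the six-membered boron chelate of the β-hydroxy ketone delivers external hydride to give the 7,9-syn diol, i.e. (9R).

Step 23
Reactants: 29 syn-diol
Product: 31 vinyl iodide diol, via vinylalanate 30 (not isolated)
Conditions: NaAlH2(OCH2CH2OMe)2, THF, 0 °C; then I2, THF, −78 °C
Reagents that add atoms: iodine, II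
Why: Hydroxyl-directed trans-hydroalumination of the propargylic alcohol puts aluminium on the distal carbon C5, and iodinolysis with retention gives the (Z)-vinyl iodide with the iodide cis to C7, the geometry the ring alkene needs.

Step 24
Reactants: 31 vinyl iodide diol
Product: 32 bis-MOM ether
Conditions: MOMCl, i-Pr2NEt, Bu4NI (cat.), CH2Cl2, 40 °C
Reagents that add atoms: chloromethyl methyl ether, COCCl
Why: Alkylation of both secondary hydroxyls gives chelating acetal ethers at O7 and O9 that will direct the addition to the C8 ketone.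

Step 25
Reactants: 32 bis-MOM ether
Product: 33 C8 alcohol
Conditions: DDQ, CH2Cl2/pH 7 buffer, 0 °C
Reagents that add atoms: none
Why: Oxidative cleavage of the PMB ether by DDQ frees only the C8 hydroxyl, with MOM, silyl and vinyl iodide groups untouched.

Step 26
Reactants: 33 C8 alcohol
Product: 34 C8 ketone
Conditions: DMP, NaHCO3, CH2Cl2, rt
Reagents that add atoms: none
Why: Dess–Martin oxidation converges the C8 epimers to a single α,α'-bis(alkoxy) ketone under neutral conditions that do not epimerise C7 or C9.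

Step 27
Reactants: 34 C8 ketone
Product: 35 tertiary hydroxy ester
Conditions: ethyl propanoate, LiN(i-Pr)2, THF, −78 °C; then 34 precomplexed with MgBr2·OEt2 (CH2Cl2), −78 °C
Reagents that add atoms: ethyl propanoate, CCC(=O)OCC
Why: Cram-chelate-controlled aldol addition of the ester enolate, with magnesium bound to the ketone and both MOM oxygens so that the enolate attacks the face carrying H-7 and H-9, sets the C8 tertiary alcohol as in the target (C17 is formed as a mixture and corrected in step 29).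

Step 28
Reactants: 35 tertiary hydroxy ester
Product: 37 lactone (C17 epimers), via dihydroxy ester 36 (not isolated)
Conditions: Me2BBr, CH2Cl2, −78 °C; aq. NaHCO3; then PPTS (cat.), CH2Cl2, rt
Reagents that add atoms: none
Why: Dimethylboron bromide cleaves both MOM acetals at low temperature, and the freed allylic 7-OH, less hindered than the 9-OH, closes the γ-lactone by transesterification.

Step 29
Reactants: 37 lactone (C17 epimers)
Product: 38 lactone (17R)
Conditions: DBU (0.5 equiv), toluene, 50 °C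
Reagents that add atoms: none
Why: Base-mediated equilibration of the enolisable C17 centre converges on the thermodynamic lactone in which the three carbon substituents on C7, C8 and C17 alternate faces (Me-18 trans to C9), which is the (17R) target configuration.

Step 30
Reactants: 38 lactone (17R)
Product: 39 epoxy lactone
Conditions: VO(acac)2 (5 mol %), t-BuOOH, CH2Cl2, 0 °C to rt
Reagents that add atoms: tert-butyl hydroperoxide, CC(C)(C)OO
Why: Vanadium-catalysed hydroxyl-directed epoxidation uses the homoallylic 9-OH on the β side chain to deliver oxygen to the β face of the trisubstituted C11=C12 alkene, while the electron-poor iodoalkene and the terminal alkene do not react.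

Step 31
Reactants: 39 epoxy lactone
Product: 40 9-acetate
Conditions: Ac2O, pyridine, DMAP (cat.), CH2Cl2, 0 °C to rt
Reagents that add atoms: acetic anhydride, CC(=O)OC(C)=O
Why: Nucleophilic-catalysed acetylation esterifies the secondary 9-OH (a target acetate) and leaves the tertiary 8-OH, which also blocks translactonisation and hemiacetal formation later.

Step 32
Reactants: 40 9-acetate
Product: 42 seco-aldehyde, via terminal diol 41 (not isolated)
Conditions: OsO4 (2 mol %), NaIO4, 2,6-lutidine, dioxane/H2O, rt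
Reagents that add atoms: osmium tetroxide, O=[Os](=O)(=O)=O; sodium periodate, [Na+].[O-]I(=O)(=O)=O
Why: Lemieux–Johnson cleavage of the only remaining electron-rich (monosubstituted) alkene gives the C4 aldehyde, since the ring alkene is already an epoxide and the iodoalkene is too electron-poor for osmylation.

Step 33
Reactants: 42 seco-aldehyde
Product: 43 macrocyclic allylic alcohol (C4 epimers)
Conditions: CrCl2 (15 equiv), NiCl2 (0.1 equiv), DMSO/THF, rt, 2 mM, slow addition
Reagents that add atoms: none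
Why: Intramolecular Nozaki–Hiyama–Kishi coupling adds the alkenylchromium from the C5 iodide to the C4 aldehyde with retention of alkene geometry (C4 cis to C7), closing the ten-membered ring in the presence of lactone, epoxide, acetate and free tertiary hydroxyl.

Step 34
Reactants: 43 macrocyclic allylic alcohol (C4 epimers)
Product: 44 macrocyclic enone
Conditions: MnO2, CH2Cl2, rt
Reagents that add atoms: none
Why: MnO2 oxidises only the allylic 4-OH (the other free hydroxyl is tertiary), converging both C4 epimers on one enone.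

Step 35
Reactants: 44 macrocyclic enone
Product: 45 (4R)-alcohol
Conditions: (S)-2-methyl-CBS-oxazaborolidine (1 equiv), catecholborane, toluene, −78 °C
Reagents that add atoms: none
Why: Corey–Bakshi–Shibata 1,2-reduction with the α-branched alkene as the large group is reagent-controlled and gives the (4R)-alcohol (2,4-anti) without touching lactone, acetate or epoxide.

Step 36
Reactants: 45 (4R)-alcohol
Product: 46 pentaol
Conditions: Bu4NF, AcOH, THF, 0 °C to rt
Reagents that add atoms: none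
Why: Acetic acid-buffered fluoride desilylation removes both TBS ethers and the TBDPS ether under near-neutral conditions that spare the epoxide, the acetate and the β-hydroxy lactone.

Step 37
Reactants: 46 pentaol
Product: 47 16-O-silyl tetraol
Conditions: TBSCl (1.1 equiv), imidazole, CH2Cl2, −20 °C
Reagents that add atoms: tert-butyldimethylsilyl chloride, CC(C)(C)[Si](C)(C)Cl
Why: Sterically selective silylation caps the only primary (allylic C16) hydroxyl so that it alone stays unacetylated.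

Step 38
Reactants: 47 16-O-silyl tetraol
Product: 48 16-O-silyl tetraacetate
Conditions: Ac2O, pyridine, DMAP, CH2Cl2, rt
Reagents that add atoms: acetic anhydride, CC(=O)OC(C)=O
Why: DMAP-catalysed acetylation esterifies the three secondary hydroxyls at C2, C4 and C14 while the hindered tertiary 8-OH does not react.

Step 39
Reactants: 48 16-O-silyl tetraacetate
Product: 49 CNP0104124.1
Conditions: HF·pyridine, pyridine, THF, 0 °C to rt
Reagents that add atoms: none
Why: Buffered fluoride cleavage of the primary silyl ether liberates the C16 alcohol under conditions too mild for acetate migration or epoxide opening.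

**Compound list**

1 | 2-methoxy-5-methylbenzoic acid | COc1ccc(C)cc1C(=O)O | starting material
2 | (S)-2-(methoxymethyl)pyrrolidine | COC[C@@H]1CCCN1 | starting material
3 | 2-methoxy-5-methylbenzoyl chloride | COc1ccc(C)cc1C(=O)Cl | intermediate
4 | chiral benzamide: (2-methoxy-5-methylphenyl)[(2S)-2-(methoxymethyl)pyrrolidin-1-yl]methanone | COc1ccc(C)cc1C(=O)N1CCC[C@H]1COC | intermediate
5 | potassium amide enolate of the 1,4-dihydro benzamide | COC1=CCC(C)=CC1=C([O-])N1CCC[C@H]1COC.[K+] | intermediate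
6 | Birch diene amide: [(1R)-2-methoxy-1,5-dimethylcyclohexa-2,5-dien-1-yl][(2S)-2-(methoxymethyl)pyrrolidin-1-yl]methanone (Me-15 β, carboxamide α on C1) | COC1=CCC(C)=C[C@@]1(C)C(=O)N1CCC[C@H]1COC | intermediate
7 | keto amide: C14 ketone, C10=C11(Me) alkene, C1 as in 6 | O=C1CCC(C)=C[C@@]1(C)C(=O)N1CCC[C@H]1COC | intermediate
8 | hydroxy amide: 14α-OH (14S), cis to the carboxamide | O[C@H]1CCC(C)=C[C@@]1(C)C(=O)N1CCC[C@H]1COC | intermediate
9 | silyl ether amide: 14α-OTBS | CC(C)(C)[Si](C)(C)O[C@H]1CCC(C)=C[C@@]1(C)C(=O)N1CCC[C@H]1COC | intermediate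
10 | neopentyl alcohol: C1 bears Me-15 (β) and CH2OH (C2, α); 14α-OTBS; C10=C11(Me) | CC(C)(C)[Si](C)(C)O[C@H]1CCC(C)=C[C@@]1(C)CO | intermediate
11 | neopentyl aldehyde: C2 = CHO | CC(C)(C)[Si](C)(C)O[C@H]1CCC(C)=C[C@@]1(C)C=O | intermediate
12 | homoallylic alcohol: (2R)-OH, allyl on C2 | CC(C)(C)[Si](C)(C)O[C@H]1CCC(C)=C[C@@]1(C)[C@H](O)CC=C | intermediate
13 | bis-silyl ether: 2-OTBS and 14-OTBS | CC(C)(C)[Si](C)(C)O[C@H]1CCC(C)=C[C@@]1(C)[C@H](O[Si](C)(C)C(C)(C)C)CC=C | intermediate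
14 | ring A enone: C12 ketone conjugated with C11(Me)=C10 | CC(C)(C)[Si](C)(C)O[C@H]1CC(=O)C(C)=C[C@@]1(C)[C@H](O[Si](C)(C)C(C)(C)C)CC=C | intermediate
15 | allylic alcohol: 12β-OH (12S) | CC(C)(C)[Si](C)(C)O[C@H]1C[C@H](O)C(C)=C[C@@]1(C)[C@H](O[Si](C)(C)C(C)(C)C)CC=C | intermediate
16 | stannylmethyl ether: 12β-OCH2SnBu3 | CC(C)(C)[Si](C)(C)O[C@H]1C[C@H](OC[Sn](CCCC)(CCCC)CCCC)C(C)=C[C@@]1(C)[C@H](O[Si](C)(C)C(C)(C)C)CC=C | intermediate
17 | alkoxymethyllithium: 12β-OCH2Li | CC(C)(C)[Si](C)(C)O[C@H]1C[C@H](OC[Li])C(C)=C[C@@]1(C)[C@H](O[Si](C)(C)C(C)(C)C)CC=C | intermediate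
18 | C9 primary alcohol: CH2OH β on C10, C11(Me)=C12 alkene | CC(C)(C)[Si](C)(C)O[C@H]1CC=C(C)[C@H](CO)[C@@]1(C)[C@H](O[Si](C)(C)C(C)(C)C)CC=C | intermediate
19 | C9 aldehyde | CC(C)(C)[Si](C)(C)O[C@H]1CC=C(C)[C@H](C=O)[C@@]1(C)[C@H](O[Si](C)(C)C(C)(C)C)CC=C | intermediate
20 | C9 carbinol: C10–CH(OH)–CH2OPMB (C9 epimers) | CC(C)(C)[Si](C)(C)O[C@H]1CC=C(C)[C@H](C(O)COCc2ccc(OC)cc2)[C@@]1(C)[C@H](O[Si](C)(C)C(C)(C)C)CC=C | intermediate
21 | ring A alkoxymethyl ketone (fragment 1): C10–C(=O)–CH2OPMB | CC(C)(C)[Si](C)(C)O[C@H]1CC=C(C)[C@H](C(=O)COCc2ccc(OC)cc2)[C@@]1(C)[C@H](O[Si](C)(C)C(C)(C)C)CC=C | intermediate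
22 | but-2-yne-1,4-diol | OCC#CCO | starting material
23 | 4-(tert-butyldiphenylsilyloxy)but-2-yn-1-ol | OCC#CCO[Si](c1ccccc1)(c1ccccc1)C(C)(C)C | intermediate
24 | 4-(tert-butyldiphenylsilyloxy)but-2-ynal (fragment 2) | O=CC#CCO[Si](c1ccccc1)(c1ccccc1)C(C)(C)C | intermediate
25 | (Z)-dibutylboron enolate of 21 (C9–OBBu2, C8=C9) | CC(C)(C)[Si](C)(C)O[C@H]1CC=C(C)[C@H](/C(OB(CCCC)CCCC)=C/OCc2ccc(OC)cc2)[C@@]1(C)[C@H](O[Si](C)(C)C(C)(C)C)CC=C | intermediate
26 | aldol adduct: C9 ketone, 8-OPMB, 7-OH, C5≡C6, 16-OTBDPS (C7/C8 mixture) | CC(C)(C)[Si](C)(C)O[C@H]1CC=C(C)[C@H](C(=O)C(OCc2ccc(OC)cc2)C(O)C#CCO[Si](c2ccccc2)(c2ccccc2)C(C)(C)C)[C@@]1(C)[C@H](O[Si](C)(C)C(C)(C)C)CC=C | intermediate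
27 | ynedione: C7 and C9 ketones, 8-OPMB (C8 epimers) | CC(C)(C)[Si](C)(C)O[C@H]1CC=C(C)[C@H](C(=O)C(OCc2ccc(OC)cc2)C(=O)C#CCO[Si](c2ccccc2)(c2ccccc2)C(C)(C)C)[C@@]1(C)[C@H](O[Si](C)(C)C(C)(C)C)CC=C | intermediate
28 | propargylic alcohol: (7S)-OH, C9 ketone | CC(C)(C)[Si](C)(C)O[C@H]1CC=C(C)[C@H](C(=O)C(OCc2ccc(OC)cc2)[C@@H](O)C#CCO[Si](c2ccccc2)(c2ccccc2)C(C)(C)C)[C@@]1(C)[C@H](O[Si](C)(C)C(C)(C)C)CC=C | intermediate
29 | syn-diol: (7S)-OH and (9R)-OH | CC(C)(C)[Si](C)(C)O[C@H]1CC=C(C)[C@H]([C@@H](O)C(OCc2ccc(OC)cc2)[C@@H](O)C#CCO[Si](c2ccccc2)(c2ccccc2)C(C)(C)C)[C@@]1(C)[C@H](O[Si](C)(C)C(C)(C)C)CC=C | intermediate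
30 | vinylalanate: sodium salt of the five-membered O7–Al–C5=C6 ring (9-oxygen shown protonated) | CC(C)(C)[Si](C)(C)O[C@H]1CC=C(C)[C@H]([C@@H](O)C(OCc2ccc(OC)cc2)[C@H]2O[Al-](OCCOC)(OCCOC)C(CO[Si](c3ccccc3)(c3ccccc3)C(C)(C)C)=C2)[C@@]1(C)[C@H](O[Si](C)(C)C(C)(C)C)CC=C.[Na+] | intermediate
31 | vinyl iodide diol: (5Z), iodide on C5 cis to C7 | CC(C)(C)[Si](C)(C)O[C@H]1CC=C(C)[C@H]([C@@H](O)C(OCc2ccc(OC)cc2)[C@@H](O)/C=C(/CO[Si](c2ccccc2)(c2ccccc2)C(C)(C)C)I)[C@@]1(C)[C@H](O[Si](C)(C)C(C)(C)C)CC=C | intermediate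
32 | bis-MOM ether: 7-OMOM, 9-OMOM | CC(C)(C)[Si](C)(C)O[C@H]1CC=C(C)[C@H]([C@@H](OCOC)C(OCc2ccc(OC)cc2)[C@@H](OCOC)/C=C(/CO[Si](c2ccccc2)(c2ccccc2)C(C)(C)C)I)[C@@]1(C)[C@H](O[Si](C)(C)C(C)(C)C)CC=C | intermediate
33 | C8 alcohol (C8 epimers) | CC(C)(C)[Si](C)(C)O[C@H]1CC=C(C)[C@H]([C@@H](OCOC)C(O)[C@@H](OCOC)/C=C(/CO[Si](c2ccccc2)(c2ccccc2)C(C)(C)C)I)[C@@]1(C)[C@H](O[Si](C)(C)C(C)(C)C)CC=C | intermediate
34 | C8 ketone | CC(C)(C)[Si](C)(C)O[C@H]1CC=C(C)[C@H]([C@@H](OCOC)C(=O)[C@@H](OCOC)/C=C(/CO[Si](c2ccccc2)(c2ccccc2)C(C)(C)C)I)[C@@]1(C)[C@H](O[Si](C)(C)C(C)(C)C)CC=C | intermediate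
35 | tertiary hydroxy ester: 8-OH as in the target, C8–CH(CH3)CO2Et (C17 epimers) | CC(C)(C)[Si](C)(C)O[C@H]1CC=C(C)[C@H]([C@@H](OCOC)[C@](O)(C(C)C(=O)OCC)[C@@H](OCOC)/C=C(/CO[Si](c2ccccc2)(c2ccccc2)C(C)(C)C)I)[C@@]1(C)[C@H](O[Si](C)(C)C(C)(C)C)CC=C | intermediate
36 | dihydroxy ester: 7-OH and 9-OH free | CC(C)(C)[Si](C)(C)O[C@H]1CC=C(C)[C@H]([C@@H](O)[C@](O)(C(C)C(=O)OCC)[C@@H](O)/C=C(/CO[Si](c2ccccc2)(c2ccccc2)C(C)(C)C)I)[C@@]1(C)[C@H](O[Si](C)(C)C(C)(C)C)CC=C | intermediate
37 | lactone (C17 epimers): γ-lactone C19–O7, 8-OH cis to C6, 9-OH free | CC(C)(C)[Si](C)(C)O[C@H]1CC=C(C)[C@H]([C@@H](O)[C@@]2(O)[C@H](/C=C(/CO[Si](c3ccccc3)(c3ccccc3)C(C)(C)C)I)OC(=O)C2C)[C@@]1(C)[C@H](O[Si](C)(C)C(C)(C)C)CC=C | intermediate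
38 | lactone (17R): Me-18 trans to C9 | CC(C)(C)[Si](C)(C)O[C@H]1CC=C(C)[C@H]([C@@H](O)[C@@]2(O)[C@H](/C=C(/CO[Si](c3ccccc3)(c3ccccc3)C(C)(C)C)I)OC(=O)[C@@H]2C)[C@@]1(C)[C@H](O[Si](C)(C)C(C)(C)C)CC=C | intermediate
39 | epoxy lactone: 11β,12β-epoxide | CC(C)(C)[Si](C)(C)O[C@H]1C[C@@H]2O[C@]2(C)[C@H]([C@@H](O)[C@@]2(O)[C@H](/C=C(/CO[Si](c3ccccc3)(c3ccccc3)C(C)(C)C)I)OC(=O)[C@@H]2C)[C@@]1(C)[C@H](O[Si](C)(C)C(C)(C)C)CC=C | intermediate
40 | 9-acetate | CC(C)(C)[Si](C)(C)O[C@H]1C[C@@H]2O[C@]2(C)[C@H]([C@@H](OC(C)=O)[C@@]2(O)[C@H](/C=C(/CO[Si](c3ccccc3)(c3ccccc3)C(C)(C)C)I)OC(=O)[C@@H]2C)[C@@]1(C)[C@H](O[Si](C)(C)C(C)(C)C)CC=C | intermediate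
41 | terminal diol from the allyl group | CC(C)(C)[Si](C)(C)O[C@H]1C[C@@H]2O[C@]2(C)[C@H]([C@@H](OC(C)=O)[C@@]2(O)[C@H](/C=C(/CO[Si](c3ccccc3)(c3ccccc3)C(C)(C)C)I)OC(=O)[C@@H]2C)[C@@]1(C)[C@H](O[Si](C)(C)C(C)(C)C)CC(O)CO | intermediate
42 | seco-aldehyde: C4 = CHO, C5 vinyl iodide | CC(C)(C)[Si](C)(C)O[C@H]1C[C@@H]2O[C@]2(C)[C@H]([C@@H](OC(C)=O)[C@@]2(O)[C@H](/C=C(/CO[Si](c3ccccc3)(c3ccccc3)C(C)(C)C)I)OC(=O)[C@@H]2C)[C@@]1(C)[C@H](O[Si](C)(C)C(C)(C)C)CC=O | intermediate
43 | macrocyclic allylic alcohol: ten-membered ring closed, (5Z), 4-OH (C4 epimers) | CC(C)(C)[Si](C)(C)O[C@H]1C[C@@H]2O[C@]2(C)[C@@H]2[C@@H](OC(C)=O)[C@@]3(O)[C@H](/C=C(/CO[Si](c4ccccc4)(c4ccccc4)C(C)(C)C)C(O)C[C@@H](O[Si](C)(C)C(C)(C)C)[C@@]12C)OC(=O)[C@@H]3C | intermediate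
44 | macrocyclic enone: C4 ketone conjugated with C5=C6 | CC(C)(C)[Si](C)(C)O[C@H]1C[C@@H]2O[C@]2(C)[C@@H]2[C@@H](OC(C)=O)[C@@]3(O)[C@H](/C=C(/CO[Si](c4ccccc4)(c4ccccc4)C(C)(C)C)C(=O)C[C@@H](O[Si](C)(C)C(C)(C)C)[C@@]12C)OC(=O)[C@@H]3C | intermediate
45 | (4R)-alcohol | CC(C)(C)[Si](C)(C)O[C@H]1C[C@@H]2O[C@]2(C)[C@@H]2[C@@H](OC(C)=O)[C@@]3(O)[C@H](/C=C(/CO[Si](c4ccccc4)(c4ccccc4)C(C)(C)C)[C@H](O)C[C@@H](O[Si](C)(C)C(C)(C)C)[C@@]12C)OC(=O)[C@@H]3C | intermediate
46 | pentaol: OH at C2, C4, C8, C14, C16; 9-OAc | O[C@H]1C[C@@H]2O[C@]2(C)[C@@H]2[C@@H](OC(C)=O)[C@@]3(O)[C@H](/C=C(/CO)[C@H](O)C[C@@H](O)[C@@]12C)OC(=O)[C@@H]3C | intermediate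
47 | 16-O-silyl tetraol: 16-OTBS | O[C@H]1C[C@@H]2O[C@]2(C)[C@@H]2[C@@H](OC(C)=O)[C@@]3(O)[C@H](/C=C(/CO[Si](C)(C)C(C)(C)C)[C@H](O)C[C@@H](O)[C@@]12C)OC(=O)[C@@H]3C | intermediate
48 | 16-O-silyl tetraacetate: OAc at C2, C4, C9, C14 | CC(=O)O[C@H]1C[C@@H]2O[C@]2(C)[C@@H]2[C@@H](OC(C)=O)[C@@]3(O)[C@H](/C=C(/CO[Si](C)(C)C(C)(C)C)[C@H](OC(C)=O)C[C@@H](OC(C)=O)[C@@]12C)OC(=O)[C@@H]3C | intermediate
49 | CNP0104124.1: (1S,2R,4R,5Z,7S,8S,9R,10S,11R,12S,14S,17R)-2,4,9,14-tetraacetoxy-11,12-epoxy-8,16-dihydroxybriar-5-en-18,7-olide | CC(=O)O[C@H]1C[C@@H]2O[C@]2(C)[C@@H]2[C@@H](OC(C)=O)[C@@]3(O)[C@H](/C=C(/CO)[C@H](OC(C)=O)C[C@@H](OC(C)=O)[C@@]12C)OC(=O)[C@@H]3C | target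

**Totals and risks**

Total step count: 39. Longest linear sequence: 37 steps (steps 1–16, then 19–39); fragment 2 takes 2 steps.

The three steps most likely to fail:

Step 13, the Still–Wittig shift onto C10, which sits next to the quaternary C1, may give [1,2]-shift or simple protonation instead. The fallback sets out from 15 and comes back at 19, replacing the [2,3] shift by a [3,3] shift. Alcohol 15 is esterified with (4-methoxybenzyloxy)acetic acid (DCC, DMAP) to the allylic glycolate ester F1. An Ireland–Claisen rearrangement (LiN(SiMe3)2, Me3SiCl, THF, −78 °C to rt) carries the glycolate α-carbon suprafacially to the β face of C10 and gives the α-alkoxy acid F2 with the alkene at C11=C12; its C9 configuration does not matter. DDQ removes the PMB group to give the α-hydroxy acid F3, and Pb(OAc)4 in benzene cleaves it oxidatively, with loss of CO2, to aldehyde 19.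

Step 27, the ester-enolate addition to the hindered bis-alkoxy ketone, may lose to enolisation or give poor control at C17. The fallback sets out from 34 and comes back at 38, using a smaller, less basic nucleophile and setting C17 by alkylation instead of equilibration. Ketone 34, still chelated by MgBr2·OEt2, is treated with the Reformatsky reagent from Zn and ethyl bromoacetate in THF to give the C17-unsubstituted hydroxy ester F4. Me2BBr and then PPTS, as in step 28, give the des-methyl lactone F5. LiN(i-Pr)2 (3.3 equiv) at −78 °C followed by MeI methylates the lactone enolate anti to the bulky C9 substituent and gives 38 directly.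

Step 33, the chromium-mediated closure of the trans-fused ten-membered ring, may be slow or give oligomers. The fallback sets out from 42 and comes back at 44, closing the same ring by acylation so that the enone forms directly and no C4 epimers arise. Aldehyde 42 is oxidised (NaClO2, NaH2PO4, 2-methyl-2-butene) to the carboxylic acid F6 and converted (EtSH, EDC, DMAP) into the S-ethyl thioester F7. Pd(PPh3)4 and Me3SnSnMe3 exchange the iodide for tin with retention to give the alkenylstannane thioester F8. A Liebeskind–Srogl macrocyclisation (Pd2(dba)3, tri(2-furyl)phosphine, copper thiophene-2-carboxylate CuO2CC4H3S, THF, high dilution) then gives enone 44.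

**Further compounds**

F1 | step 13 | allylic glycolate ester of 15: 12β-OC(=O)CH2OPMB | CC(C)(C)[Si](C)(C)O[C@H]1C[C@H](OC(=O)COCc2ccc(OC)cc2)C(C)=C[C@@]1(C)[C@H](O[Si](C)(C)C(C)(C)C)CC=C
F2 | step 13 | α-alkoxy acid: C10(β)–CH(OPMB)–CO2H, C11=C12 alkene (C9 epimers) | CC(C)(C)[Si](C)(C)O[C@H]1CC=C(C)[C@H](C(OCc2ccc(OC)cc2)C(=O)O)[C@@]1(C)[C@H](O[Si](C)(C)C(C)(C)C)CC=C
F3 | step 13 | α-hydroxy acid: C10(β)–CH(OH)–CO2H | CC(C)(C)[Si](C)(C)O[C@H]1CC=C(C)[C@H](C(O)C(=O)O)[C@@]1(C)[C@H](O[Si](C)(C)C(C)(C)C)CC=C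
F4 | step 27 | C17-unsubstituted hydroxy ester: 8-OH as in the target, C8–CH2CO2Et | CC(C)(C)[Si](C)(C)O[C@H]1CC=C(C)[C@H]([C@@H](OCOC)[C@](O)(CC(=O)OCC)[C@@H](OCOC)/C=C(/CO[Si](c2ccccc2)(c2ccccc2)C(C)(C)C)I)[C@@]1(C)[C@H](O[Si](C)(C)C(C)(C)C)CC=C
F5 | step 27 | des-methyl lactone: as 38 without the C17 methyl | CC(C)(C)[Si](C)(C)O[C@H]1CC=C(C)[C@H]([C@@H](O)[C@@]2(O)[C@H](/C=C(/CO[Si](c3ccccc3)(c3ccccc3)C(C)(C)C)I)OC(=O)C2)[C@@]1(C)[C@H](O[Si](C)(C)C(C)(C)C)CC=C
F6 | step 33 | seco-acid: C4 = CO2H | CC(C)(C)[Si](C)(C)O[C@H]1C[C@@H]2O[C@]2(C)[C@H]([C@@H](OC(C)=O)[C@@]2(O)[C@H](/C=C(/CO[Si](c3ccccc3)(c3ccccc3)C(C)(C)C)I)OC(=O)[C@@H]2C)[C@@]1(C)[C@H](O[Si](C)(C)C(C)(C)C)CC(=O)O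
F7 | step 33 | S-ethyl thioester: C4 = C(=O)SEt | CC(C)(C)[Si](C)(C)O[C@H]1C[C@@H]2O[C@]2(C)[C@H]([C@@H](OC(C)=O)[C@@]2(O)[C@H](/C=C(/CO[Si](c3ccccc3)(c3ccccc3)C(C)(C)C)I)OC(=O)[C@@H]2C)[C@@]1(C)[C@H](O[Si](C)(C)C(C)(C)C)CC(=O)SCC
F8 | step 33 | alkenylstannane thioester: SnMe3 on C5 in place of iodide | CC(C)(C)[Si](C)(C)O[C@H]1C[C@@H]2O[C@]2(C)[C@H]([C@@H](OC(C)=O)[C@@]2(O)[C@H](/C=C(/CO[Si](c3ccccc3)(c3ccccc3)C(C)(C)C)[Sn](C)(C)C)OC(=O)[C@@H]2C)[C@@]1(C)[C@H](O[Si](C)(C)C(C)(C)C)CC(=O)SCC
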